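**Plan**
- Retrosynthesis: cut the C15–O ester; cut C14–C15 and C13–C16 (carboalumination, formaldehyde) and C12–C13 (acetylide alkylation); cut C9–C11 as a Johnson–Claisen retron (O7 to C9); then cut ring B at C8–C9 and C5–C6.
- Enabling feature: ring B is a C7=C8 cyclohexene with C17 on C8 and H on C9, i.e. the Claisen-transposed form of a 2-methylcyclohex-2-enone (C7=O, C8=C9). Its C6–C7–C8(C17) unit is a butan-2-one 1,3-dianion synthon, and C5 and C9 both hang on quaternary C10, so C5 can be the β-carbon of a ring-A cyclohexa-2,5-dienone and C9 a masked formyl carbon.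
- Forward: ring A first, as the achiral dienone acetal 6; ring B is annulated in one pot (Michael C5–C6, aldol condensation C8=C9); then C4 gem-dimethylation, C1=C2 hydrogenation, C7 reduction, Claisen to C9, C3 reduction, chain growth and esterification.
- Stereochemistry: C10 and C5 from a catalytic desymmetrisation (arm by catalyst, face by substrate); C7–OH (temporary) by axial hydride attack; C9 by suprafacial [3,3] shift; C3 by a bulky hydride (axial OH); 13E by syn-carbometalation; the acyl stereocentre is bought.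

Key step: step 4

Assumption: (S)-3-methylpentanoic acid is taken as commercially available; the (S,S)-ligand of step 4 is assumed to select the arm that gives 11 as drawn (otherwise the (R,R)-ligand is used).
Remark: read from the SMILES, the decalin is (3S,5S,9R,10S) with the 3-hydroxyl axial and trans to C20, which decides for a bulky hydride in step 10. Labdane numbering is used in the text (C17 on C8, C18/C19 on C4, C20 on C10). Bicyclic names use naphthalene locants 1 = C9, 2 = C8, 3 = C7, 4 = C6, 4a = C5, 5 = C4, 6 = C3, 7 = C2, 8 = C1, 8a = C10.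

Step 1
Reactants: 1 (E)-1-methoxy-3-(trimethylsilyloxy)buta-1,3-diene; 2 methacrolein
Product: 4 rac-4-formyl-4-methylcyclohex-2-en-1-one, via cycloadduct 3 (not isolated)
Conditions: toluene, 80 °C; then 0.1 M HCl, THF, 0 °C
Reagents that add atoms: none
Why: Diels–Alder reaction of the 1-alkoxy-3-silyloxydiene with the α-substituted enal joins the methoxy-bearing carbon to the formyl-bearing carbon, and mild acid unmasks the ketone and eliminates methanol; the racemate suffices because step 3 removes the stereocentre.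

Step 2
Reactants: 4 rac-4-formyl-4-methylcyclohex-2-en-1-one
Product: 5 rac-4-(1,3-dioxolan-2-yl)-4-methylcyclohex-2-en-1-one
Conditions: HOCH2CH2OH (1.2 equiv), PPTS (cat.), benzene, reflux, Dean–Stark trap
Reagents that add atoms: ethylene glycol, OCCO
Why: Acid-catalysed acetalisation is much faster at the aldehyde than at the conjugated ketone; the dioxolane masks C9, prevents deformylation of the later dienone and makes the C9 substituent larger than the C20 methyl.

Step 3
Reactants: 5 rac-4-(1,3-dioxolan-2-yl)-4-methylcyclohex-2-en-1-one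
Product: 6 4-(1,3-dioxolan-2-yl)-4-methylcyclohexa-2,5-dien-1-one
Conditions: DDQ, 1,4-dioxane, reflux
Reagents that add atoms: none
Why: Quinone dehydrogenation of a 4,4-disubstituted cyclohex-2-enone at C1–C2 should give the cross-conjugated, achiral dienone in which C5 and C1 are enantiotopic β-carbons.

Step 4
Reactants: 6 4-(1,3-dioxolan-2-yl)-4-methylcyclohexa-2,5-dien-1-one; 7 methyl 3-oxopentanoate
Product: 11 methyl (4aS,8aR)-2,8a-dimethyl-3,6-dioxo-3,4,4a,5,6,8a-hexahydronaphthalene-4-carboxylate, via Michael adduct 8 (not isolated), via keto aldehyde 9 (not isolated), via aldol 10 (not isolated)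
Conditions: La(OiPr)3 (10 mol %), (S,S)-NMe-linked BINOL (10 mol %), THF, 0 °C to rt; then 2 M HCl, THF, 50 °C
Reagents that add atoms: none
Why: Proposed new method: the La(OiPr)3/linked-BINOL complex should bind the chelated enolate of 7 and the dienone carbonyl so that C6 adds to C5 (Michael addition) on one of the two enantiotopic enone arms, which fixes C10 and C5 at once; acid then frees the C9 aldehyde, and the C8 enol of the C7 ketone closes ring B by a 6-(enolendo)-exo-trig aldol addition followed by dehydration to the C8=C9 enone. The closest known reaction types are the lanthanum linked-BINOL catalysed Michael addition of β-keto esters to cyclohex-2-enone, catalytic desymmetrisations of 4,4-disubstituted cyclohexa-2,5-dienones by conjugate addition, and the Robinson-type Michael/aldol annulation of β-keto esters. The arm (absolute configuration of C10 and C5) is under catalyst control and the face under substrate control: C6 should enter anti to the dioxolane, on the side of the smaller C20 methyl, which places C6 trans to C9 and gives the trans ring fusion; C6 itself stays epimerisable and the carbinol centres of 10 vanish on dehydration. The step needs mono-addition (one equivalent of 7; the product enone arm is more hindered than the dienone), arm selection, and a single aldol mode. The last is secured because the aldehyde has no α-hydrogen and only C8 can reach C9 in a six-membered closure that can dehydrate.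

Step 5
Reactants: 11 methyl (4aS,8aR)-2,8a-dimethyl-3,6-dioxo-3,4,4a,5,6,8a-hexahydronaphthalene-4-carboxylate
Product: 13 methyl (4aS,8aS)-2,5,5,8a-tetramethyl-3,6-dioxo-3,4,4a,5,6,8a-hexahydronaphthalene-4-carboxylate, via monomethyl ketone 12 (not isolated)
Conditions: LiN(iPr)2 (2.1 equiv), THF, −78 °C; MeI (1.1 equiv); LiN(iPr)2 (1.2 equiv); MeI (2 equiv), −78 to −30 °C
Reagents that add atoms: iodomethane, CI
Why: Enolate alkylation: the first equivalent of base parks ring B as its β-keto ester enolate, further base removes the only remaining acidic hydrogens (α′ at C4 of the ring-A enone, C10 being quaternary), and two methylations give the gem-dimethyl group without a new stereocentre.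

Step 6
Reactants: 13 methyl (4aS,8aS)-2,5,5,8a-tetramethyl-3,6-dioxo-3,4,4a,5,6,8a-hexahydronaphthalene-4-carboxylate
Product: 14 (4aS,8aS)-2,5,5,8a-tetramethyl-4,4a,5,8a-tetrahydronaphthalene-3,6-dione
Conditions: LiCl, H2O, DMSO, 140 °C
Reagents that add atoms: none
Why: Krapcho dealkoxycarbonylation (chloride attack on the methyl ester, loss of carbon dioxide) removes the activating ester and the labile C6 stereocentre.

Step 7
Reactants: 14 (4aS,8aS)-2,5,5,8a-tetramethyl-4,4a,5,8a-tetrahydronaphthalene-3,6-dione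
Product: 15 (4aS,8aS)-2,5,5,8a-tetramethyl-4,4a,5,7,8,8a-hexahydronaphthalene-3,6-dione
Conditions: H2 (1 atm), RhCl(PPh3)3 (5 mol %), benzene–EtOH, rt
Reagents that add atoms: none
Why: Homogeneous hydrogenation should saturate the disubstituted C1=C2 bond and leave the trisubstituted, α-methylated C8=C9 enone, as in the selective reduction of the less substituted bond of cross-conjugated steroid dienones.

Step 8
Reactants: 15 (4aS,8aS)-2,5,5,8a-tetramethyl-4,4a,5,7,8,8a-hexahydronaphthalene-3,6-dione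
Product: 16 (3R,4aS,8aS)-3-hydroxy-2,5,5,8a-tetramethyl-3,4,4a,7,8,8a-hexahydronaphthalen-6(5H)-one
Conditions: NaBH4, CeCl3·7H2O, MeOH, −78 °C
Reagents that add atoms: none
Why: Luche reduction: hydride should attack the C7 enone carbonyl in 1,2-fashion and axially, from the face opposite C20, so the new C7 hydroxyl is equatorial and cis to C20 (as with 4-en-3-one steroids), while the neopentyl C3 ketone reacts much more slowly at this temperature.

Step 9
Reactants: 16 (3R,4aS,8aS)-3-hydroxy-2,5,5,8a-tetramethyl-3,4,4a,7,8,8a-hexahydronaphthalen-6(5H)-one; 17 triethyl orthoacetate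
Product: 19 ethyl 2-[(1R,4aS,8aS)-2,5,5,8a-tetramethyl-6-oxo-1,4,4a,5,6,7,8,8a-octahydronaphthalen-1-yl]acetate, via ketene acetal 18 (not isolated)
Conditions: 17 (excess), EtCO2H (cat.), 140 °C, ethanol distilled off
Reagents that add atoms: none
Why: Johnson–Claisen rearrangement: the suprafacial [3,3] shift should carry the two-carbon ester unit from O7 to C9 on the same face (cis to C20), which sets C9 and moves the double bond to C7=C8; delivery of carbon beside an angular methyl in this way is known for steroidal 4-en-3-ols.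

Step 10
Reactants: 19 ethyl 2-[(1R,4aS,8aS)-2,5,5,8a-tetramethyl-6-oxo-1,4,4a,5,6,7,8,8a-octahydronaphthalen-1-yl]acetate
Product: 21 (1R,4aS,6S,8aS)-1-(2-hydroxyethyl)-2,5,5,8a-tetramethyl-1,4,4a,5,6,7,8,8a-octahydronaphthalen-6-ol, via hydroxy ester 20 (not isolated)
Conditions: LiBH(s-Bu)3, THF, −78 °C; then LiAlH4, 0 °C
Reagents that add atoms: none
Why: Hydride reduction: the bulky borohydride should approach the C3 ketone equatorially, avoiding the axial hydrogens on C1 and C5, to give the axial alcohol trans to C20 (as with 4,4-dimethyl-3-oxo terpenoids), and LiAlH4 then reduces the ester to the primary alcohol.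

Step 11
Reactants: 21 (1R,4aS,6S,8aS)-1-(2-hydroxyethyl)-2,5,5,8a-tetramethyl-1,4,4a,5,6,7,8,8a-octahydronaphthalen-6-ol
Product: 22 (1R,4aS,6S,8aS)-1-(2-iodoethyl)-2,5,5,8a-tetramethyl-1,4,4a,5,6,7,8,8a-octahydronaphthalen-6-ol
Conditions: I2, PPh3, imidazole, CH2Cl2, 0 °C
Reagents that add atoms: iodine, II
Why: Appel-type iodination should take the unhindered primary alcohol only, the axial neopentyl C3 hydroxyl being too hindered to be activated at 0 °C.

Step 12
Reactants: 22 (1R,4aS,6S,8aS)-1-(2-iodoethyl)-2,5,5,8a-tetramethyl-1,4,4a,5,6,7,8,8a-octahydronaphthalen-6-ol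
Product: 23 (1R,4aS,6S,8aS)-1-(but-3-yn-1-yl)-2,5,5,8a-tetramethyl-1,4,4a,5,6,7,8,8a-octahydronaphthalen-6-ol
Conditions: LiC≡CH·H2NCH2CH2NH2 (3 equiv), DMSO, rt
Reagents that add atoms: lithium acetylide (ethylenediamine complex), [Li]C#C
Why: SN2 alkylation of the acetylide by the primary iodide adds C13 and C14; the free C3 hydroxyl is only deprotonated.

Step 13
Reactants: 23 (1R,4aS,6S,8aS)-1-(but-3-yn-1-yl)-2,5,5,8a-tetramethyl-1,4,4a,5,6,7,8,8a-octahydronaphthalen-6-ol
Product: 25 (1R,4aS,6S,8aS)-1-[(3E)-5-hydroxy-3-methylpent-3-en-1-yl]-2,5,5,8a-tetramethyl-1,4,4a,5,6,7,8,8a-octahydronaphthalen-6-ol, via alkenylalane 24 (not isolated)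
Conditions: AlMe3 (4 equiv), Cp2ZrCl2 (25 mol %), CH2Cl2, 0 °C to rt; then (CH2O)n, 0 °C to rt
Reagents that add atoms: trimethylaluminium, C[Al](C)C; formaldehyde (as paraformaldehyde), C=O
Why: Negishi carboalumination adds methyl and aluminium syn across the terminal alkyne with methyl on the internal carbon, and trapping of the alkenylalane with formaldehyde proceeds with retention, which fixes 13E; the C7=C8 bond is inert.

Step 14
Reactants: 25 (1R,4aS,6S,8aS)-1-[(3E)-5-hydroxy-3-methylpent-3-en-1-yl]-2,5,5,8a-tetramethyl-1,4,4a,5,6,7,8,8a-octahydronaphthalen-6-ol; 26 (S)-3-methylpentanoic acid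
Product: 27 (2E)-5-[(1R,4aS,6S,8aS)-6-hydroxy-2,5,5,8a-tetramethyl-1,4,4a,5,6,7,8,8a-octahydronaphthalen-1-yl]-3-methylpent-2-en-1-yl (3S)-3-methylpentanoate (CNP0307530.1)
Conditions: EDC·HCl, DMAP (cat.), CH2Cl2, 0 °C
Reagents that add atoms: none
Why: Steglich esterification should acylate the primary allylic hydroxyl far faster than the axial neopentyl C3 hydroxyl, and the acid's stereocentre, β to the carbonyl, cannot epimerise.

**Compound list**
1 | (E)-1-methoxy-3-(trimethylsilyloxy)buta-1,3-diene | CO/C=C/C(=C)O[Si](C)(C)C | starting material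
2 | methacrolein | CC(=C)C=O | starting material
3 | 2-methoxy-1-methyl-4-(trimethylsilyloxy)cyclohex-3-ene-1-carbaldehyde (racemic) | COC1C=C(O[Si](C)(C)C)CCC1(C)C=O | intermediate (not isolated)
4 | rac-4-formyl-4-methylcyclohex-2-en-1-one | CC1(C=O)CCC(=O)C=C1 | intermediate
5 | rac-4-(1,3-dioxolan-2-yl)-4-methylcyclohex-2-en-1-one | CC1(C2OCCO2)CCC(=O)C=C1 | intermediate
6 | 4-(1,3-dioxolan-2-yl)-4-methylcyclohexa-2,5-dien-1-one (achiral) | CC1(C2OCCO2)C=CC(=O)C=C1 | intermediate
7 | methyl 3-oxopentanoate | CCC(=O)CC(=O)OC | starting material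
8 | methyl 2-[(1S,6R)-6-(1,3-dioxolan-2-yl)-6-methyl-3-oxocyclohex-4-en-1-yl]-3-oxopentanoate (C6 epimers) | CCC(=O)C(C(=O)OC)[C@@H]2CC(=O)C=C[C@@]2(C)C1OCCO1 | intermediate (not isolated)
9 | methyl 2-[(1S,6R)-6-formyl-6-methyl-3-oxocyclohex-4-en-1-yl]-3-oxopentanoate (C6 epimers) | CCC(=O)C(C(=O)OC)[C@@H]1CC(=O)C=C[C@@]1(C)C=O | intermediate (not isolated)
10 | methyl (4aS,8aR)-1-hydroxy-2,8a-dimethyl-3,6-dioxo-1,2,3,4,4a,5,6,8a-octahydronaphthalene-4-carboxylate (C6, C8, C9 unassigned) | CC1C(=O)C(C(=O)OC)[C@@H]2CC(=O)C=C[C@@]2(C)C1O | intermediate (not isolated)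
11 | methyl (4aS,8aR)-2,8a-dimethyl-3,6-dioxo-3,4,4a,5,6,8a-hexahydronaphthalene-4-carboxylate (trans ring fusion; C6 epimers or enol) | C1=C(C)C(=O)C(C(=O)OC)[C@@H]2CC(=O)C=C[C@@]12C | intermediate
12 | methyl (4aS,8aR)-2,5,8a-trimethyl-3,6-dioxo-3,4,4a,5,6,8a-hexahydronaphthalene-4-carboxylate (C4 unassigned) | C1=C(C)C(=O)C(C(=O)OC)[C@@H]2C(C)C(=O)C=C[C@@]12C | intermediate (not isolated)
13 | methyl (4aS,8aS)-2,5,5,8a-tetramethyl-3,6-dioxo-3,4,4a,5,6,8a-hexahydronaphthalene-4-carboxylate | C1=C(C)C(=O)C(C(=O)OC)[C@@H]2C(C)(C)C(=O)C=C[C@@]12C | intermediate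
14 | (4aS,8aS)-2,5,5,8a-tetramethyl-4,4a,5,8a-tetrahydronaphthalene-3,6-dione | C1=C(C)C(=O)C[C@@H]2C(C)(C)C(=O)C=C[C@@]12C | intermediate
15 | (4aS,8aS)-2,5,5,8a-tetramethyl-4,4a,5,7,8,8a-hexahydronaphthalene-3,6-dione | C1=C(C)C(=O)C[C@@H]2C(C)(C)C(=O)CC[C@@]12C | intermediate
16 | (3R,4aS,8aS)-3-hydroxy-2,5,5,8a-tetramethyl-3,4,4a,7,8,8a-hexahydronaphthalen-6(5H)-one (C7–OH cis to C20) | C1=C(C)[C@H](O)C[C@@H]2C(C)(C)C(=O)CC[C@@]12C | intermediate
17 | triethyl orthoacetate | CCOC(C)(OCC)OCC | starting material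
18 | (3R,4aS,8aS)-3-[(1-ethoxyethenyl)oxy]-2,5,5,8a-tetramethyl-3,4,4a,7,8,8a-hexahydronaphthalen-6(5H)-one | C1=C(C)[C@H](OC(=C)OCC)C[C@@H]2C(C)(C)C(=O)CC[C@@]12C | intermediate (not isolated)
19 | ethyl 2-[(1R,4aS,8aS)-2,5,5,8a-tetramethyl-6-oxo-1,4,4a,5,6,7,8,8a-octahydronaphthalen-1-yl]acetate | CCOC(=O)C[C@@H]1C(C)=CC[C@@H]2C(C)(C)C(=O)CC[C@@]12C | intermediate
20 | ethyl 2-[(1R,4aS,6S,8aS)-6-hydroxy-2,5,5,8a-tetramethyl-1,4,4a,5,6,7,8,8a-octahydronaphthalen-1-yl]acetate | CCOC(=O)C[C@@H]1C(C)=CC[C@@H]2C(C)(C)[C@@H](O)CC[C@@]12C | intermediate (not isolated)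
21 | (1R,4aS,6S,8aS)-1-(2-hydroxyethyl)-2,5,5,8a-tetramethyl-1,4,4a,5,6,7,8,8a-octahydronaphthalen-6-ol | OCC[C@@H]1C(C)=CC[C@@H]2C(C)(C)[C@@H](O)CC[C@@]12C | intermediate
22 | (1R,4aS,6S,8aS)-1-(2-iodoethyl)-2,5,5,8a-tetramethyl-1,4,4a,5,6,7,8,8a-octahydronaphthalen-6-ol | ICC[C@@H]1C(C)=CC[C@@H]2C(C)(C)[C@@H](O)CC[C@@]12C | intermediate
23 | (1R,4aS,6S,8aS)-1-(but-3-yn-1-yl)-2,5,5,8a-tetramethyl-1,4,4a,5,6,7,8,8a-octahydronaphthalen-6-ol | C#CCC[C@@H]1C(C)=CC[C@@H]2C(C)(C)[C@@H](O)CC[C@@]12C | intermediate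
24 | (E)-alkenyldimethylalane from 23 (C14–AlMe2 cis to C16; C3 oxygen as its dimethylaluminium alkoxide; ring configuration as in 23) | C[Al](C)/C=C(\C)CC[C@@H]1C(C)=CC[C@@H]2C(C)(C)[C@@H](O[Al](C)C)CC[C@@]12C | intermediate (not isolated)
25 | (1R,4aS,6S,8aS)-1-[(3E)-5-hydroxy-3-methylpent-3-en-1-yl]-2,5,5,8a-tetramethyl-1,4,4a,5,6,7,8,8a-octahydronaphthalen-6-ol | OC/C=C(\C)CC[C@@H]1C(C)=CC[C@@H]2C(C)(C)[C@@H](O)CC[C@@]12C | intermediate
26 | (S)-3-methylpentanoic acid | CC[C@H](C)CC(=O)O | starting material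
27 | (2E)-5-[(1R,4aS,6S,8aS)-6-hydroxy-2,5,5,8a-tetramethyl-1,4,4a,5,6,7,8,8a-octahydronaphthalen-1-yl]-3-methylpent-2-en-1-yl (3S)-3-methylpentanoate | CC[C@H](C)CC(=O)OC/C=C(\C)CC[C@@H]1C(C)=CC[C@@H]2C(C)(C)[C@@H](O)CC[C@@]12C | target

Total steps: 14. Longest linear sequence: 14 steps (from 1 and 2 to 27).

**Steps most likely to fail**

1. Step 4 (Proposed new method). What may go wrong: poor discrimination between the two enone arms (low enantiomeric purity), attack on the dioxolane face (cis ring fusion), a second Michael addition to the remaining enone, or closure of C8 onto C1 instead of onto C9. The fallback uses known chemistry, sets out from 2 and returns at 11. A Diels–Alder reaction of 2 with 1-(dimethylamino)-3-(tert-butyldimethylsilyloxy)buta-1,3-diene under a chiral (salen)CrSbF6 Lewis acid (trivalent chromium; the catalyst enantiomer that leads to the R aldehyde) should give the endo cycloadduct (1R,2S)-4-[tert-butyl(dimethyl)silyl]oxy-2-(dimethylamino)-1-methylcyclohex-3-ene-1-carbaldehyde F1. Dilute aqueous acid then gives (R)-4-formyl-4-methylcyclohex-2-en-1-one F2, and acetalisation as in step 2 gives (R)-4-(1,3-dioxolan-2-yl)-4-methylcyclohex-2-en-1-one F3. LiN(iPr)2 followed by PhSeCl gives the α′-selenide (4R)-4-(1,3-dioxolan-2-yl)-4-methyl-6-(phenylselanyl)cyclohex-2-en-1-one F4, a chiral stand-in for the dienone. DBU-catalysed Michael addition of 7 (anti to the dioxolane) and then 2 M HCl give methyl (4aS,8aR)-2,8a-dimethyl-3,6-dioxo-7-(phenylselanyl)-3,4,4a,5,6,7,8,8a-octahydronaphthalene-4-carboxylate F5. H2O2 oxidation and syn-elimination of the selenoxide restore C1=C2 and return to 11.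

2. Step 9. What may go wrong: acid-induced ionisation of the allylic alcohol or its orthoester and elimination to a ring-B diene, or a rearrangement too slow to compete, because carbon must reach C9 beside quaternary C10 on the face of C20. The fallback sets out from 16 and returns at 23. LiBH(s-Bu)3 first reduces the C3 ketone to (3R,4aS,6S,8aS)-2,5,5,8a-tetramethyl-3,4,4a,5,6,7,8,8a-octahydronaphthalene-3,6-diol F6. KH and Bu3SnCH2I etherify the less hindered allylic hydroxyl to (3R,4aS,6S,8aS)-2,5,5,8a-tetramethyl-3-[(tributylstannyl)methoxy]-3,4,4a,5,6,7,8,8a-octahydronaphthalen-6-ol F7. n-BuLi effects tin–lithium exchange and a Still–Wittig [2,3] rearrangement, which delivers one carbon to C9 on the same face and gives (1R,4aS,6S,8aR)-1-(hydroxymethyl)-2,5,5,8a-tetramethyl-1,4,4a,5,6,7,8,8a-octahydronaphthalen-6-ol F8. I2, PPh3 and imidazole give (1R,4aS,6S,8aR)-1-(iodomethyl)-2,5,5,8a-tetramethyl-1,4,4a,5,6,7,8,8a-octahydronaphthalen-6-ol F9. LiCH2C≡CSiMe3 gives (1R,4aS,6S,8aS)-2,5,5,8a-tetramethyl-1-[4-(trimethylsilyl)but-3-yn-1-yl]-1,4,4a,5,6,7,8,8a-octahydronaphthalen-6-ol F10, and K2CO3 in MeOH removes silicon and returns to 23.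

3. Step 5. What may go wrong: methylation on carbon or oxygen of the ring-B β-keto ester enolate, or an incomplete second methylation at C4. The fallback sets out from 11 and returns at 13. Me3SiCHN2 in MeOH–toluene should O-methylate the enolised β-keto ester to the neutral enol ether methyl (4aR,8aS)-3-methoxy-2,8a-dimethyl-6-oxo-4a,5,6,8a-tetrahydronaphthalene-4-carboxylate F11, in which C4 carries the only acidic hydrogens. LiN(iPr)2 and MeI, applied twice, give methyl (4aS,8aS)-3-methoxy-2,5,5,8a-tetramethyl-6-oxo-4a,5,6,8a-tetrahydronaphthalene-4-carboxylate F12, and dilute aqueous HCl hydrolyses the enol ether and returns to 13.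

**Further compounds**
F1 | step 4 | (1R,2S)-4-[tert-butyl(dimethyl)silyl]oxy-2-(dimethylamino)-1-methylcyclohex-3-ene-1-carbaldehyde | O=C[C@]1(C)CCC(O[Si](C)(C)C(C)(C)C)=C[C@@H]1N(C)C
F2 | step 4 | (R)-4-formyl-4-methylcyclohex-2-en-1-one | O=C1C=C[C@](C)(C=O)CC1
F3 | step 4 | (R)-4-(1,3-dioxolan-2-yl)-4-methylcyclohex-2-en-1-one | O=C1C=C[C@](C)(C2OCCO2)CC1
F4 | step 4 | (4R)-4-(1,3-dioxolan-2-yl)-4-methyl-6-(phenylselanyl)cyclohex-2-en-1-one | O=C1C=C[C@](C)(C2OCCO2)CC1[Se]c1ccccc1
F5 | step 4 | methyl (4aS,8aR)-2,8a-dimethyl-3,6-dioxo-7-(phenylselanyl)-3,4,4a,5,6,7,8,8a-octahydronaphthalene-4-carboxylate | C1=C(C)C(=O)C(C(=O)OC)[C@@H]2CC(=O)C([Se]c3ccccc3)C[C@@]12C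
F6 | step 9 | (3R,4aS,6S,8aS)-2,5,5,8a-tetramethyl-3,4,4a,5,6,7,8,8a-octahydronaphthalene-3,6-diol | C1=C(C)[C@H](O)C[C@@H]2C(C)(C)[C@@H](O)CC[C@@]12C
F7 | step 9 | (3R,4aS,6S,8aS)-2,5,5,8a-tetramethyl-3-[(tributylstannyl)methoxy]-3,4,4a,5,6,7,8,8a-octahydronaphthalen-6-ol | C1=C(C)[C@H](OC[Sn](CCCC)(CCCC)CCCC)C[C@@H]2C(C)(C)[C@@H](O)CC[C@@]12C
F8 | step 9 | (1R,4aS,6S,8aR)-1-(hydroxymethyl)-2,5,5,8a-tetramethyl-1,4,4a,5,6,7,8,8a-octahydronaphthalen-6-ol | OC[C@@H]1C(C)=CC[C@@H]2C(C)(C)[C@@H](O)CC[C@@]12C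
F9 | step 9 | (1R,4aS,6S,8aR)-1-(iodomethyl)-2,5,5,8a-tetramethyl-1,4,4a,5,6,7,8,8a-octahydronaphthalen-6-ol | IC[C@@H]1C(C)=CC[C@@H]2C(C)(C)[C@@H](O)CC[C@@]12C
F10 | step 9 | (1R,4aS,6S,8aS)-2,5,5,8a-tetramethyl-1-[4-(trimethylsilyl)but-3-yn-1-yl]-1,4,4a,5,6,7,8,8a-octahydronaphthalen-6-ol | C[Si](C)(C)C#CCC[C@@H]1C(C)=CC[C@@H]2C(C)(C)[C@@H](O)CC[C@@]12C
F11 | step 5 | methyl (4aR,8aS)-3-methoxy-2,8a-dimethyl-6-oxo-4a,5,6,8a-tetrahydronaphthalene-4-carboxylate | C1=C(C)C(OC)=C(C(=O)OC)[C@@H]2CC(=O)C=C[C@@]12C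
F12 | step 5 | methyl (4aS,8aS)-3-methoxy-2,5,5,8a-tetramethyl-6-oxo-4a,5,6,8a-tetrahydronaphthalene-4-carboxylate | C1=C(C)C(OC)=C(C(=O)OC)[C@@H]2C(C)(C)C(=O)C=C[C@@]12C
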